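4 questions are put to 3 flasks with equal charges, which differ in how the first or second end groups go in.

| setting | elm | ash | oak | cedar | autumn | noon | spring |
|---|---|---|---|---|---|---|---|
| first end groups | 0.40 M | 0.56 M | 0.88 M | 0.40 M | 0.40 M (fed, over 50 min) | 0.40 M | 0.40 M |
| second end groups | 0.38 M | 0.38 M | 0.38 M | 0.57 M | 0.380 M | 0.380 M | 0.380 M (fed, over 50 min) |
| remark | run made earlier | run made earlier | run made earlier | run made earlier | all else is in the flask from the start; the feed brings no volume worth counting | everything together at the start | all else is in the flask from the start; the feed brings no volume worth counting |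
| time |  |  |  |  | 80 min | 80 min | 80 min |

| run | time / min | links / % | first end groups / % |
|---|---|---|---|
| elm | 4.00 | 6 | 88 |
| elm | 6.00 | 10 | 86 |
| elm | 8.00 | 14 | 83 |
| elm | 15.0 | 15 | 69 |
| elm | 20.0 | 18 | 66 |
| elm | 30.0 | 22 | 56 |
| elm | 50.0 | 24 | 41 |
| ash | 5.00 | 8 | 87 |
| ash | 8.00 | 7 | 80 |
| ash | 12.0 | 15 | 73 |
| ash | 20.0 | 17 | 66 |
| ash | 30.0 | 18 | 56 |
| ash | 40.0 | 18 | 51 |
| ash | 60.0 | 22 | 41 |
| oak | 10.0 | 10 | 79 |
| oak | 20.0 | 13 | 69 |
| oak | 30.0 | 11 | 63 |
| oak | 40.0 | 14 | 62 |
| oak | 50.0 | 10 | 62 |
| oak | 60.0 | 16 | 65 |
| cedar | 5.00 | 10 | 82 |
| cedar | 10.0 | 16 | 70 |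
| cedar | 20.0 | 29 | 53 |
| cedar | 30.0 | 31 | 45 |
| cedar | 60.0 | 40 | 26 |

(readings scatter by 1.5 percentage points)

- the flask with the highest amount of links, in percent of the first end groups charged ("all alike" if they lie within 1.5 percentage points) (autumn / noon / spring / all alike)
- final links, as a percentage of the first end groups charged, in autumn
- final links, as a percentage of the first end groups charged, in noon
- final links, as a percentage of the first end groups charged, in spring

- a reading or a percentage of links counts all its forms, free or not

Elm has noon's charges, and its links rose 2 percentage points over the last 20.0 min, so noon is reckoned at elm's last reading, 24%. A fed species enters on a ramp and then stays in, so the part of its charge already in, averaged over the run, is 0.688, the feed mean. Each link joins a first to a second end group, so this reckoning gives each fed flask the feed mean times noon's links, 16.5%, which is less than noon, and puts noon first. It replaces a curve by its mean, so the result must check it.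

The forecast differs, with autumn first and 42%, 28% and 20% for autumn, noon and spring, on the ground that feeding the first end groups keeps their ratio to the second end groups low, which “raises selectivity”. The flasks give 17.2% in autumn, 24.8% in noon and 12.7% in spring, so noon stands highest.

    first end groups + second end groups → links (k = 7.83 × 10⁻⁴ M⁻¹ s⁻¹)
    first end groups + second end groups → rings, rate k2*[first end groups] as long as [second end groups] is above zero (k = 2.00 × 10⁻⁴ s⁻¹)
    second end groups ⇌ dormant form (K = 1.97, k = 3.41 × 10⁻⁴ s⁻¹)
    crystals ⇌ links, rate k4*(cs4 - [links]) while solid is left; crystals form when [links] > cs4 (solubility = 4.70 mM, k = 0.0302 s⁻¹)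

At 27.6 min in noon, the half-life of second end groups by the link step is 67 min, while their exchange with the dormant form, a resting state, relaxes with a half-life of 22.5 min, a shorter time. The rings step in noon uses first end groups 2.5 times as fast as the link step at 27.6 min, and 66 times as fast at 80.0 min. The feed mean 0.688 on noon's links gives 17.1%, beside autumn's 17.2%, while spring lies 4.4 points below it. For autumn fed over 15.0 min, the feed mean is 0.906, which gives 22.5%, and that flask ended at 21.7%.

(The earlier runs and the new flask stem from a simulated flask with made-up constants, and the scatter is random.)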